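**Assumption (one line):** gibberellane locants (C1–C19) are used for positions, "β" means the face of ring A opposite the lactone bridge, SMILES strings are authoritative for configuration, and the enantiomer of the amino-acid co-catalyst (step 5) and of the resolving amine (step 10) is the one found by experiment to give the structures shown.

## Retrosynthetic overview

1. Target 28 ← global deprotection of 26; ring B (C5–C6) is closed last by Rh-carbenoid insertion of diazo ester 25 into the CH2 that bridges the ring-A lactone.
2. 25 ← 23, made by Ni-catalysed reductive conjugate coupling (C9–C10) of bridgehead bromo-lactone 22 (ring A) with bicyclic enone 11 (rings C/D).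
3. 11 ← prochiral cyclohexanone 9 by an enantioselective Pd/amino-acid desymmetrising α-alkenylation (C13–C16, ring D), then dehydrogenation; 9 ← Robinson annulation of aldehyde 4 with methyl vinyl ketone.
4. 22 ← 3-methoxybenzoic acid by Birch reductive methylation, resolution, pseudo-acid bromide lactonisation, exo-dihydroxylation and acetonide formation.
5. Ring order: C, then D (fragment 1); A with its lactone (fragment 2); union; B last.

## Route

**Step 1**
Reactants: 1 methyl 4-oxobutanoate; 2 2,3-dibromoprop-1-ene
Product: 4 methyl 5-bromo-3-formylhex-5-enoate (racemic), via enamine 3 (not isolated)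
Conditions: pyrrolidine, K2CO3, Et2O, 0 °C; then 2, MeCN, 60 °C; then aq. AcOH/NaOAc
Reagents that add atoms: none
Why: Stork enamine alkylation – the aldehyde enamine is allylated by the reactive allylic bromide (N-allylation/aza-Claisen) and hydrolysed, while the vinylic bromide and the ester are inert.

**Step 2**
Reactants: 4 methyl 5-bromo-3-formylhex-5-enoate; 5 but-3-en-2-one
Product: 6 methyl 5-bromo-3-formyl-3-(3-oxobutyl)hex-5-enoate (racemic)
Conditions: pyrrolidine (20 mol%), AcOH (20 mol%), MeCN, 0 °C → rt
Reagents that add atoms: none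
Why: Amine-catalysed Michael addition of the α-branched aldehyde to the enone builds the quaternary carbon (future C8); it is racemic, which is harmless because the centre becomes non-stereogenic in 9.

**Step 3**
Reactants: 6 methyl 5-bromo-3-formyl-3-(3-oxobutyl)hex-5-enoate
Product: 7 methyl 2-[1-(2-bromoprop-2-en-1-yl)-4-oxocyclohex-2-en-1-yl]acetate (racemic)
Conditions: TsOH·H2O (10 mol%), toluene, 80 °C, Dean–Stark
Reagents that add atoms: none
Why: Intramolecular aldol condensation (second stage of a Robinson annulation) of the 1,5-keto-aldehyde gives the 4,4-disubstituted cyclohexenone.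

**Step 4**
Reactants: 7 methyl 2-[1-(2-bromoprop-2-en-1-yl)-4-oxocyclohex-2-en-1-yl]acetate
Product: 9 methyl 2-[1-(2-bromoprop-2-en-1-yl)-4-oxocyclohexyl]acetate (achiral), via silyl enol ether 8 (not isolated)
Conditions: Et3SiH, RhCl(PPh3)3 (1 mol%), THF, 50 °C; then 1 M HCl, THF, rt
Reagents that add atoms: none
Why: Rh-catalysed 1,4-hydrosilylation of the enone followed by hydrolysis saturates only the conjugated C=C (vinyl bromide and ester untouched) and gives the prochiral ketone.

**Step 5**
Reactants: 9 methyl 2-[1-(2-bromoprop-2-en-1-yl)-4-oxocyclohexyl]acetate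
Product: 10 methyl 2-[(1R,5R)-6-methylidene-4-oxobicyclo[3.2.1]octan-1-yl]acetate
Conditions: Pd(OAc)2 (5 mol%), PPh3 (10 mol%), the appropriate proline enantiomer (30 mol%), K3PO4, MeOH, 60 °C
Reagents that add atoms: none
Why: Proposed new method: enantioselective desymmetrising intramolecular α-alkenylation of a 4,4-disubstituted cyclohexanone – the chiral amino acid forms rapidly equilibrating enamines towards the two enantiotopic α-carbons, Pd(0) inserts into the tethered vinyl bromide, and the proline carboxylate binds Pd so that C–C bond formation occurs on one enamine only, forming C13–C16 (ring D with its exocyclic methylene) and fixing C8 and C13 independently of the similar size of the two C8 substituents; the closest known reaction types are the Pd/proline co-catalysed desymmetrising α-arylation of 4-substituted cyclohexanones with aryl bromides and the racemic Pd-catalysed ketone α-alkenylation with vinyl halides.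

**Step 6**
Reactants: 10 methyl 2-[(1R,5R)-6-methylidene-4-oxobicyclo[3.2.1]octan-1-yl]acetate
Product: 11 methyl 2-[(1S,5R)-6-methylidene-4-oxobicyclo[3.2.1]oct-2-en-1-yl]acetate
Conditions: IBX (2 equiv), DMSO, 70 °C
Reagents that add atoms: none
Why: IBX dehydrogenation of the ketone can only go towards C11/C9 because the other α-carbon (C13) is a bridgehead, giving the C9=C11 enone needed for the union.

**Step 7**
Reactants: 12 3-bromophenol
Product: 13 1-bromo-3-methoxybenzene
Conditions: MeI, K2CO3, acetone, reflux
Reagents that add atoms: iodomethane (CI)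
Why: Williamson ether synthesis protects the phenol as the methyl ether that later becomes the C10 enol ether.

**Step 8**
Reactants: 13 1-bromo-3-methoxybenzene
Product: 15 3-methoxybenzoic acid, via Grignard reagent 14 (not isolated)
Conditions: Mg, THF, reflux; CO2, −20 °C; aq. HCl
Reagents that add atoms: carbon dioxide (O=C=O)
Why: Grignard carboxylation installs the future C19 carboxyl meta to the methoxy group.

**Step 9**
Reactants: 15 3-methoxybenzoic acid
Product: 17 3-methoxy-1-methylcyclohexa-2,5-diene-1-carboxylic acid (racemic), via dilithium dienediolate 16 (not isolated)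
Conditions: Li (3.1 equiv), NH3(l)/THF, t-BuOH (1 equiv), −78 °C; MeI; NH4Cl, then pH 5 at 0 °C
Reagents that add atoms: iodomethane (CI)
Why: Birch reduction–alkylation – the carboxylate directs 1,4-reduction with the meta-methoxy group retained on a vinylic carbon, and the dianion is methylated α to the carboxylate, giving C4 (quaternary), the C5=C10 enol ether and the C2=C3 alkene in one operation.

**Step 10**
Reactants: 17 3-methoxy-1-methylcyclohexa-2,5-diene-1-carboxylic acid (racemic)
Product: 18 (R)-3-methoxy-1-methylcyclohexa-2,5-diene-1-carboxylic acid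
Conditions: 1-phenylethylamine (0.55 equiv) as a single enantiomer, EtOAc/hexane, recrystallise; liberate with cold aq. NaH2PO4/citric acid
Reagents that add atoms: none
Why: Classical resolution by diastereomeric salt crystallisation supplies the C4 configuration; the basic salt form also keeps the acid-sensitive enol ether intact.

**Step 11**
Reactants: 18 (R)-3-methoxy-1-methylcyclohexa-2,5-diene-1-carboxylic acid
Product: 20 (1S,5R)-5-bromo-1-methyl-6-oxabicyclo[3.2.1]oct-2-en-7-one, via keto acid 19 (not isolated)
Conditions: 1 M HCl, THF, 0 °C, 30 min; extract, dry; then (COBr)2, DMF (cat.), CH2Cl2, 0 °C → rt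
Reagents that add atoms: water (O); oxalyl bromide (O=C(Br)C(=O)Br)
Why: Enol ether hydrolysis gives the γ-keto acid, whose acyl bromide adds across the ketone (bromide to C10, carbonyl oxygen to the acyl carbon) to give the bridged pseudo-acid bromide; the 1,3-bridge can only close cis, so C10 is set by C4, and the bridgehead α-bromo lactone can neither ionise nor eliminate.

**Step 12**
Reactants: 20 (1S,5R)-5-bromo-1-methyl-6-oxabicyclo[3.2.1]oct-2-en-7-one
Product: 21 5-bromo-2,3-dihydroxy-1-methyl-6-oxabicyclo[3.2.1]octan-7-one (cis-diol, both OH on the face away from the O–C(=O) bridge; 2β,3β in gibberellane terms)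
Conditions: OsO4 (2 mol%), NMO, acetone/H2O (10:1), 0 °C → rt
Reagents that add atoms: N-methylmorpholine N-oxide (C[N+]1([O-])CCOCC1); water (O)
Why: Upjohn dihydroxylation – osmium attacks the alkene from the exo face anti to the lactone bridge, giving the cis-diol on the same side as the C4 methyl group.

**Step 13**
Reactants: 21 5-bromo-2,3-dihydroxy-1-methyl-6-oxabicyclo[3.2.1]octan-7-one
Product: 22 acetonide of 21 (2,3-O-isopropylidene bridgehead bromo-lactone)
Conditions: Me2C(OMe)2, PPTS (cat.), CH2Cl2, rt
Reagents that add atoms: 2,2-dimethoxypropane (COC(C)(C)OC)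
Why: Acetal exchange protects the cis-diol as a dioxolane that survives the reductive, basic and carbenoid steps.

**Step 14**
Reactants: 11 methyl 2-[(1S,5R)-6-methylidene-4-oxobicyclo[3.2.1]oct-2-en-1-yl]acetate; 22 acetonide bromo-lactone
Product: 23 C9–C10-coupled triethylsilyl enol ether (the bicyclo[3.2.1]octene of 11 now carries the lactone bridgehead of 22 at C9, anti to the methylidene-bearing bridge, and OSiEt3 at C12)
Conditions: NiCl2·glyme (10 mol%), neocuproine (10 mol%), Mn powder (2 equiv), Et3SiCl (1.5 equiv), DMF, 25 °C
Reagents that add atoms: chlorotriethylsilane (CC[Si](Cl)(CC)CC)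
Why: Ni-catalysed reductive conjugate addition (cross-electrophile coupling through a silyloxy-allylnickel) joins the configurationally fixed bridgehead α-acyloxy radical to the enone β-carbon on the face anti to the C15–C16 bridge, setting C9, and leaves the C12 ketone masked as its silyl enol ether.

**Step 15**
Reactants: 23 C9–C10-coupled triethylsilyl enol ether
Product: 25 α-diazo ester of 23 (diazo group at C6), via trifluoroacetyl ester 24 (not isolated)
Conditions: LiHMDS, THF, −78 °C; CF3CO2CH2CF3; then MsN3, Et3N, H2O (1 equiv), MeCN, rt; aq. NH4Cl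
Reagents that add atoms: methanesulfonyl azide (CS(=O)(=O)N=[N+]=[N-])
Why: Detrifluoroacetylative diazo transfer (Regitz type) works because the ester CH2 is the only acidic position (lactone without α-H, ketone masked).

**Step 16**
Reactants: 25 α-diazo ester
Product: 26 tetracyclic methyl ester (rings A–D complete; 2,3-acetonide, 12-silyl enol ether, 19,10-lactone)
Conditions: Rh2(esp)2 (1 mol%), CH2Cl2, 40 °C, slow addition (0.005 M)
Reagents that add atoms: none
Why: Rh(II)-carbenoid intramolecular 1,5 C–H insertion closes ring B – the carbenoid has no β-hydrogens, the favoured rotamer about C9–C10 holds C8 next to C5 and away from C1, only the cis-fused ring B/lactone junction is strain-free so C6 enters on the lactone face (H-5 retained on the opposite face), and the ester settles trans to the bulky C4 (equilibrated with DBU if needed).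

**Step 17**
Reactants: 26 tetracyclic methyl ester
Product: 28 target, 2β,3β-dihydroxy-12-oxo-20-norgibberell-16-ene-7,19-dioic acid 19,10-lactone (CNP0307952.1), via lithium carboxylate 27 (not isolated)
Conditions: n-PrSLi (6 equiv), HMPA, 25 °C; then AcOH/H2O/THF (3:1:1), 40 °C
Reagents that add atoms: none
Why: Thiolate SN2 demethylation frees the hindered C7 acid without base-induced retro-aldol at C3, and mild aqueous acid then hydrolyses the acetonide and the silyl enol ether without disturbing the exocyclic methylene or the lactone.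

## Compound list

1 | methyl 4-oxobutanoate | O=CCCC(=O)OC | starting material
2 | 2,3-dibromoprop-1-ene | C=C(Br)CBr | starting material
3 | methyl (E)-4-(pyrrolidin-1-yl)but-3-enoate | COC(=O)C/C=C/N1CCCC1 | intermediate
4 | methyl 5-bromo-3-formylhex-5-enoate (racemic) | C=C(Br)CC(C=O)CC(=O)OC | intermediate
5 | but-3-en-2-one | CC(=O)C=C | starting material
6 | methyl 5-bromo-3-formyl-3-(3-oxobutyl)hex-5-enoate (racemic) | C=C(Br)CC(C=O)(CCC(C)=O)CC(=O)OC | intermediate
7 | methyl 2-[1-(2-bromoprop-2-en-1-yl)-4-oxocyclohex-2-en-1-yl]acetate (racemic) | C=C(Br)CC1(CC(=O)OC)C=CC(=O)CC1 | intermediate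
8 | methyl 2-[1-(2-bromoprop-2-en-1-yl)-4-(triethylsilyloxy)cyclohex-3-en-1-yl]acetate (racemic) | C=C(Br)CC1(CC(=O)OC)CC=C(O[Si](CC)(CC)CC)CC1 | intermediate
9 | methyl 2-[1-(2-bromoprop-2-en-1-yl)-4-oxocyclohexyl]acetate | C=C(Br)CC1(CC(=O)OC)CCC(=O)CC1 | intermediate
10 | methyl 2-[(1R,5R)-6-methylidene-4-oxobicyclo[3.2.1]octan-1-yl]acetate | C=C1C[C@]2(CC(=O)OC)C[C@H]1C(=O)CC2 | intermediate
11 | methyl 2-[(1S,5R)-6-methylidene-4-oxobicyclo[3.2.1]oct-2-en-1-yl]acetate | C=C1C[C@]2(CC(=O)OC)C[C@H]1C(=O)C=C2 | intermediate
12 | 3-bromophenol | Oc1cccc(Br)c1 | starting material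
13 | 1-bromo-3-methoxybenzene | COc1cccc(Br)c1 | intermediate
14 | (3-methoxyphenyl)magnesium bromide | COc1cccc([Mg]Br)c1 | intermediate
15 | 3-methoxybenzoic acid | COc1cccc(C(=O)O)c1 | intermediate
16 | dilithium (3-methoxycyclohexa-2,5-dien-1-ylidene)methanediolate | [Li+].[Li+].COC1=CC(=C([O-])[O-])C=CC1 | intermediate
17 | 3-methoxy-1-methylcyclohexa-2,5-diene-1-carboxylic acid (racemic) | COC1=CC(C)(C(=O)O)C=CC1 | intermediate
18 | (R)-3-methoxy-1-methylcyclohexa-2,5-diene-1-carboxylic acid | COC1=C[C@](C)(C(=O)O)C=CC1 | intermediate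
19 | (S)-1-methyl-5-oxocyclohex-2-ene-1-carboxylic acid | O=C1C[C@](C)(C(=O)O)C=CC1 | intermediate
20 | (1S,5R)-5-bromo-1-methyl-6-oxabicyclo[3.2.1]oct-2-en-7-one | Br[C@@]12CC=C[C@@](C)(C(=O)O1)C2 | intermediate
21 | 5-bromo-2,3-dihydroxy-1-methyl-6-oxabicyclo[3.2.1]octan-7-one (2,3-cis-diol anti to the lactone bridge) | Br[C@@]12C[C@H](O)[C@H](O)[C@@](C)(C(=O)O1)C2 | intermediate
22 | 2,3-O-isopropylidene derivative of 21 | Br[C@@]12C[C@H](OC(C)(C)O3)[C@H]3[C@@](C)(C(=O)O1)C2 | intermediate
23 | C9–C10-coupled triethylsilyl enol ether (seco-ring-B methyl ester) | C=C1C[C@]2(CC(=O)OC)C[C@H]1C(O[Si](CC)(CC)CC)=C[C@H]2[C@@]12C[C@H](OC(C)(C)O3)[C@H]3[C@@](C)(C(=O)O1)C2 | intermediate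
24 | α-trifluoroacetyl derivative of 23 (at C6) | C=C1C[C@]2(C(C(=O)C(F)(F)F)C(=O)OC)C[C@H]1C(O[Si](CC)(CC)CC)=C[C@H]2[C@@]12C[C@H](OC(C)(C)O3)[C@H]3[C@@](C)(C(=O)O1)C2 | intermediate
25 | α-diazo ester (diazo at C6) | C=C1C[C@]2(C(=[N+]=[N-])C(=O)OC)C[C@H]1C(O[Si](CC)(CC)CC)=C[C@H]2[C@@]12C[C@H](OC(C)(C)O3)[C@H]3[C@@](C)(C(=O)O1)C2 | intermediate
26 | tetracyclic methyl ester (2,3-acetonide, 12-triethylsilyl enol ether, 19,10-lactone) | C=C1C[C@]23C[C@H]1C(O[Si](CC)(CC)CC)=C[C@H]2[C@@]12C[C@H](OC(C)(C)O4)[C@H]4[C@@](C)(C(=O)O1)[C@H]2[C@@H]3C(=O)OC | intermediate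
27 | lithium carboxylate of 26 (C7) | [Li+].C=C1C[C@]23C[C@H]1C(O[Si](CC)(CC)CC)=C[C@H]2[C@@]12C[C@H](OC(C)(C)O4)[C@H]4[C@@](C)(C(=O)O1)[C@H]2[C@@H]3C(=O)[O-] | intermediate
28 | 2β,3β-dihydroxy-12-oxo-20-norgibberell-16-ene-7,19-dioic acid 19,10-lactone (CNP0307952.1) | C=C1C[C@]23C[C@H]1C(=O)C[C@H]2[C@@]12C[C@H](O)[C@H](O)[C@@](C)(C(=O)O1)[C@H]2[C@@H]3C(=O)O | target

## Step count and convergence

- Total step count: 17 (fragment 11: steps 1–6; fragment 22: steps 7–13; union and endgame: steps 14–17).
- Longest linear sequence: 11 steps (steps 7–13, then 14–17), i.e. 11/17 of the total.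

## Steps most likely to fail, with fallbacks

**Step 5 (the proposed new desymmetrising α-alkenylation).** Risks are low enantioselectivity or a sluggish enamine/Pd handshake. The fallback uses known chemistry, sets out from 7 and rejoins at 11. IBX (or DDQ) dehydrogenation of 7 gives the achiral cross-conjugated dienone methyl 2-[1-(2-bromoprop-2-en-1-yl)-4-oxocyclohexa-2,5-dien-1-yl]acetate F1. An ene-reductase of the Old Yellow Enzyme family (NADPH recycled with glucose/GDH) reduces one of the two enantiotopic C=C bonds to give methyl 2-[(1R)-1-(2-bromoprop-2-en-1-yl)-4-oxocyclohex-2-en-1-yl]acetate F2. F2 can enolise only towards C13, so a standard Pd-catalysed intramolecular ketone α-alkenylation (Pd2(dba)3, bulky phosphine, KOt-Bu, THF) closes ring D and delivers 11 directly; steps 4–6 are bypassed.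

**Step 14 (nickel-catalysed union).** The bridgehead α-acyloxy radical must meet a β-carbon flanked by a quaternary centre; fragmentation of the radical or simple reduction may compete. The fallback leaves the nickel cross-electrophile manifold for a tin hydride radical-chain Giese addition and installs the enol silane separately. It sets out from 22 and 11: Bu3SnH (syringe pump) and AIBN in benzene at 80 °C give the C9–C10-coupled ketone F3. Kinetic enolisation (LiHMDS, Et3SiCl, THF, −78 °C; only C11 is enolisable next to the ketone) then returns to the route at 23.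

**Step 16 (ring-B closure by C–H insertion).** The C5–H bonds are electronically deactivated by the neighbouring lactone oxygen and carbonyl, and insertion at C1–H or intermolecular carbene loss may compete. The fallback changes the bond-forming event from a concerted electrophilic insertion to a stepwise radical C–H alkylation: a cobalt(II) porphyrin metalloradical catalyst (toluene, 60–80 °C) converts 25 into an α-cobalt(III)-alkyl radical that abstracts H-5 by 1,5-hydrogen-atom transfer and closes the ring by radical substitution. This is governed by geometry and not by the hydridic character of the C–H bond. It sets out from 25 and rejoins at 26; no new compound is made (F0).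

## Further compounds

F1 | step 5 | methyl 2-[1-(2-bromoprop-2-en-1-yl)-4-oxocyclohexa-2,5-dien-1-yl]acetate | C=C(Br)CC1(CC(=O)OC)C=CC(=O)C=C1
F2 | step 5 | methyl 2-[(1R)-1-(2-bromoprop-2-en-1-yl)-4-oxocyclohex-2-en-1-yl]acetate | C=C(Br)C[C@]1(CC(=O)OC)CCC(=O)C=C1
F3 | step 14 | C9–C10-coupled ketone (12-oxo analogue of 23) | C=C1C[C@]2(CC(=O)OC)C[C@H]1C(=O)C[C@H]2[C@@]12C[C@H](OC(C)(C)O3)[C@H]3[C@@](C)(C(=O)O1)C2
F0 | step 16 | none | none
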